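13.3 mM of coupling partner against 19 mM of substrate is the number to start from. The partner is the smaller charge, so it is the limiting reagent if one partner makes one product, and product then stops at 70.0% of the substrate charged.

| flask | substrate | coupling partner | protic impurity | remark | time |
|---|---|---|---|---|---|
| Friday's | 19 mM | 13.3 mM | 1.3 mM | run made earlier |  |
| Saturday's | 19 mM | 13.3 mM | 2.1 mM | run made earlier |  |
| flask | 19 mM | 13.3 mM | 0.950 mM |  | 15 h |

| run | time / h | product / % | substrate / % |
|---|---|---|---|
| Friday's | 5.00 | 65.3 | 34.9 |
| Friday's | 10.0 | 63.4 | 31.6 |
| Friday's | 15.0 | 62.6 | 32.5 |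
| Friday's | 20.0 | 63.6 | 33.0 |
| Saturday's | 1.33 | 25.8 | 73.4 |
| Saturday's | 3.00 | 48.3 | 52.3 |
| Saturday's | 8.00 | 60.8 | 35.1 |
| Saturday's | 20.0 | 59.2 | 34.6 |

(each reading ± 1 percentage point)



- concentration of product at 15 h, in mM
- concentration of substrate at 15 h, in mM
- concentration of intermediate at 15 h, in mM

I reckon the flask from its start and from its end, then join the two. Saturday's first reading gives 3.69 mM h⁻¹ of product, averaged up to 1.33 h. At the end, Saturday's last two readings average 11.4 mM. The starting line reaches that level at 3.09 h. The asked 15 h lies well beyond this, and Saturday is flat from 8.00 h, so I treat the flask as finished.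

Now the plateau. Friday's last three readings average 12.0 mM of product, less than the partner charge. Call the toll the coupling partner missing from the plateau per mM of protic impurity charged. Friday's toll is 0.994, which puts this flask's product at 12.4 mM.

That toll rests on one run. Saturday's toll is 0.905. The difference, on Friday's impurity, is 0.610% of the substrate charged, against 1 percentage point on a reading, so I pool them. The partner missing in both runs, over the impurity charged in both, gives a pooled toll of 0.939. This flask's product is then 12.4 mM. Friday's missing mass, which I guess is intermediate, is 0.842 mM. I carry that amount over to this flask unchanged, as a rough guess, and its substrate is then 5.76 mM.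

The forecast gives 12.4 mM of product, 6.1 mM of substrate and 0.5 mM of intermediate, which is my product with less intermediate and more substrate, and it calls the split tentative: “the mass gap is only a few points”.

The flask gives 12.4 mM of product, 5.96 mM of substrate and 0.639 mM of intermediate.

    substrate ⇌ intermediate + leaving ligand (K = 0.00140 M, k = 6.20 × 10⁻⁵ s⁻¹)
    coupling partner + intermediate → product (k = 8.04 M⁻¹ s⁻¹)
    coupling partner + protic impurity → quenched reagent (k = 0.0312 M⁻¹ s⁻¹)

In this flask the coupling partner is already at 0 mM by 7.50 h, with 0.895 mM of quenched reagent standing beside it. Now use the toll on the neighbouring flask charged with 0.38 mM of protic impurity. It predicts 12.9 mM of product, and that flask holds 12.9 mM.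

All runs are calculated with constants of no real substance, noise included.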